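**Retrosynthetic overview**

1. Eryvarin Q ⇐ tris-MOM aldehyde 31 ⇐ (CH2OH → CHO, CO2Me → CH2OH) benzofuran ester 29 ⇐ trans-2,3-dihydrobenzofuran ester 25 by selenoxide elimination across C2–C3.
2. The strategy rests on furan C2, which is bonded only to O1, to C3 and to C1' of ring B. Cutting O1–C2 and C2–C3 together makes C2 the benzylic carbon of a ring-B sulfonium ylide, and O1–C7a–C3a–C3(CO2Me) an ortho-quinone methide of ring A ([4+1]).
3. Quinone methide precursor 12 ⇐ aryl glyoxylate 8 ⇐ two directed ortho-metalations of resorcinol bis-MOM ether (prenyl, then dimethyl oxalate), with chelation-controlled release of the O1 phenol.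
4. Sulfonium salt 21 ⇐ 4,6-dibromoresorcinol by two successive Br/Li exchanges (prenyl, then CHO), reduction, bromide, Me2S.
5. Ring order: rings A and B are bought as benzene rings; the furan ring is the only ring built (step 13) and is aromatised in steps 14–15.

Key step: step 13

Remark: the target is achiral, so 10–12 and 24–28 are carried as racemates (one enantiomer drawn for 25–28). Prenyl = 3-methylbut-2-en-1-yl, MOM = methoxymethyl.

**Ring A fragment**

Step 1
Reactants: 1 resorcinol
Product: 2 1,3-bis(methoxymethoxy)benzene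
Conditions: MOMCl (2.5 equiv), i-Pr2NEt (3 equiv), CH2Cl2, 0 °C → rt
Reagents that add atoms: chloromethyl methyl ether, COCCl
Why: Double O-alkylation of the phenols by the α-chloro ether (Williamson-type acetal formation) should mask both oxygens as base-stable, lithium-coordinating MOM ethers.

Step 2
Reactants: 2 1,3-bis(methoxymethoxy)benzene; 3 prenyl bromide
Product: 5 1,3-bis(methoxymethoxy)-2-prenylbenzene, via aryllithium 4 (not isolated)
Conditions: n-BuLi (1.1 equiv), THF, 0 °C → rt; CuI (10 mol %), then prenyl bromide, −78 °C → rt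
Reagents that add atoms: none
Why: Directed ortho-metalation takes place at the carbon flanked by both OMOM groups, and CuI-assisted allylic substitution of prenyl bromide by the aryllithium should give the linear prenyl arene.

Step 3
Reactants: 5 1,3-bis(methoxymethoxy)-2-prenylbenzene; 6 dimethyl oxalate
Product: 8 methyl 2-[2,4-bis(methoxymethoxy)-3-prenylphenyl]-2-oxoacetate, via aryllithium 7 (not isolated)
Conditions: n-BuLi (1.2 equiv), TMEDA, THF, −20 → 0 °C; cannulated into dimethyl oxalate (3 equiv), THF, −78 °C; aq. NH4Cl
Reagents that add atoms: none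
Why: A second directed ortho-metalation at the remaining position ortho to an OMOM group, followed by acylation of the aryllithium with excess oxalate under inverse addition, should stop at the aryl glyoxylate because the tetrahedral adduct survives at −78 °C.

Step 4
Reactants: 8 methyl 2-[2,4-bis(methoxymethoxy)-3-prenylphenyl]-2-oxoacetate
Product: 9 methyl 2-[2-hydroxy-4-(methoxymethoxy)-3-prenylphenyl]-2-oxoacetate
Conditions: MgBr2·OEt2 (2.5 equiv), toluene–Et2O, rt; aq. NH4Cl
Reagents that add atoms: none
Why: In this chelation-assisted acetal ether cleavage MgBr2 binds between the ketone oxygen and the ortho OMOM group and bromide removes the methoxymethyl carbon, so only the MOM ether next to the carbonyl (the future O1) should be lost while the para one, which cannot chelate, stays.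

Step 5
Reactants: 9 methyl 2-[2-hydroxy-4-(methoxymethoxy)-3-prenylphenyl]-2-oxoacetate
Product: 10 methyl 2-hydroxy-2-[2-hydroxy-4-(methoxymethoxy)-3-prenylphenyl]acetate (racemic)
Conditions: NaBH4 (0.6 equiv), MeOH–THF, −20 °C; aq. NH4Cl
Reagents that add atoms: none
Why: Chemoselective borohydride reduction of the ketone of an α-keto ester, far more electrophilic than the ester, should give the mandelate, whose uncontrolled benzylic stereocentre is destroyed in step 13.

Step 6
Reactants: 10 methyl 2-hydroxy-2-[2-hydroxy-4-(methoxymethoxy)-3-prenylphenyl]acetate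
Product: 11 methyl 2-acetoxy-2-[2-acetoxy-4-(methoxymethoxy)-3-prenylphenyl]acetate (racemic)
Conditions: Ac2O (3 equiv), pyridine, DMAP (cat.), CH2Cl2, 0 °C → rt
Reagents that add atoms: acetic anhydride, CC(=O)OC(C)=O
Why: Exhaustive DMAP-catalysed acylation esterifies phenol and secondary alcohol, installing the benzylic acetate leaving group with a base too weak to trigger elimination.

Step 7
Reactants: 11 methyl 2-acetoxy-2-[2-acetoxy-4-(methoxymethoxy)-3-prenylphenyl]acetate
Product: 12 methyl 2-acetoxy-2-[2-hydroxy-4-(methoxymethoxy)-3-prenylphenyl]acetate (racemic)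
Conditions: NH4OAc (5 equiv), MeOH–H2O (4:1), rt; used without storage
Reagents that add atoms: none
Why: In this chemoselective transesterification the aryl acetate, with the better leaving group, is methanolysed under neutral buffering while the alkyl acetate survives, and the near-neutral pH keeps the freed phenol protonated so that the quinone methide is not released early.

**Ring B fragment**

Step 8
Reactants: 13 4,6-dibromoresorcinol
Product: 14 1,5-dibromo-2,4-bis(methoxymethoxy)benzene
Conditions: MOMCl (2.5 equiv), i-Pr2NEt (3 equiv), CH2Cl2, 0 °C → rt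
Reagents that add atoms: chloromethyl methyl ether, COCCl
Why: The same double phenol O-alkylation as in step 1 gives the bis-acetal needed for the organolithium steps.

Step 9
Reactants: 14 1,5-dibromo-2,4-bis(methoxymethoxy)benzene; 3 prenyl bromide
Product: 16 1-bromo-2,4-bis(methoxymethoxy)-5-prenylbenzene, via aryllithium 15 (not isolated)
Conditions: n-BuLi (1.0 equiv), THF, −78 °C; CuI (10 mol %), prenyl bromide (1.5 equiv), −78 → 0 °C
Reagents that add atoms: none
Why: Bromine–lithium exchange with one equivalent of n-BuLi should stop at the monolithio arene, since a second exchange on the aryl anion is disfavoured, and allylic substitution on prenyl bromide installs the side chain at the future C5' of ring B.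

Step 10
Reactants: 16 1-bromo-2,4-bis(methoxymethoxy)-5-prenylbenzene
Product: 18 2,4-bis(methoxymethoxy)-5-prenylbenzaldehyde, via aryllithium 17 (not isolated)
Conditions: n-BuLi (1.1 equiv), THF, −78 °C; DMF (3 equiv), −78 °C → rt; aq. NH4Cl
Reagents that add atoms: N,N-dimethylformamide, CN(C)C=O
Why: A second bromine–lithium exchange and formylation of the aryllithium with DMF (Bouveault-type aldehyde synthesis) places the one-carbon unit that becomes furan C2.

Step 11
Reactants: 18 2,4-bis(methoxymethoxy)-5-prenylbenzaldehyde
Product: 19 [2,4-bis(methoxymethoxy)-5-prenylphenyl]methanol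
Conditions: NaBH4, MeOH, 0 °C
Reagents that add atoms: none
Why: Borohydride reduction of the aryl aldehyde to the benzylic alcohol leaves the MOM ethers and the alkene untouched.

Step 12
Reactants: 19 [2,4-bis(methoxymethoxy)-5-prenylphenyl]methanol
Product: 21 [2,4-bis(methoxymethoxy)-5-prenylbenzyl]dimethylsulfonium bromide, via benzyl bromide 20 (not isolated)
Conditions: CBr4 (1.2 equiv), PPh3 (1.2 equiv), CH2Cl2, 0 °C; then Me2S (10 equiv), 0 °C → rt; trituration with Et2O
Reagents that add atoms: carbon tetrabromide, BrC(Br)(Br)Br; dimethyl sulfide, CSC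
Why: Appel bromination under neutral conditions gives the labile electron-rich benzyl bromide, which is intercepted in the same flask by SN2 alkylation of dimethyl sulfide, so the MOM groups never meet acid.

**Union and endgame**

Step 13
Reactants: 12 methyl 2-acetoxy-2-[2-hydroxy-4-(methoxymethoxy)-3-prenylphenyl]acetate; 21 [2,4-bis(methoxymethoxy)-5-prenylbenzyl]dimethylsulfonium bromide
Product: 25 methyl trans-2-[2,4-bis(methoxymethoxy)-5-prenylphenyl]-6-(methoxymethoxy)-7-prenyl-2,3-dihydrobenzofuran-3-carboxylate (racemic), via sulfonium ylide 22 (not isolated), via ortho-quinone methide 23 (not isolated), via betaine 24 (not isolated)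
Conditions: 21 (1.5 equiv), Cs2CO3 (3.5 equiv), MeCN, 0 °C; slow addition of 12; → rt
Reagents that add atoms: none
Why: Cs2CO3 deprotonates the phenol of 12, whose phenoxide expels the benzylic acetate (1,4-elimination) to give ortho-quinone methide 23 with the ester on its methide carbon, while the same base reversibly deprotonates 21 at its benzylic carbon to give ylide 22. Conjugate addition of the ylide carbon to the methide carbon forms C2–C3 and rearomatises ring A to betaine 24, and the phenoxide then displaces dimethyl sulfide at the benzylic carbon with inversion, forming O1–C2. The closest known reaction is the [4+1] annulation of ortho-quinone methides with sulfonium ylides to trans-2,3-dihydrobenzofurans, applied here to a semi-stabilised benzyl ylide and an ester-bearing methide. The furan ring closes by 5-exo-tet substitution. C3 is set in the addition and C2 in the SN2 closure, the trans relationship following from closure through the betaine rotamer with aryl and ester anti and from base equilibration at the acidic C3, and the product is racemic because nothing chiral is present (both centres vanish in steps 14–15). The step needs 1,4- and not 1,2-attack of the ylide and C–C bond formation ahead of O-benzylation of the phenoxide: the first is secured by the aromaticity of ring A, regained only on attack at the methide carbon, the second by fast acetate loss from the phenoxide and the low stationary concentration of ylide.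

Step 14
Reactants: 25 methyl trans-2-[2,4-bis(methoxymethoxy)-5-prenylphenyl]-6-(methoxymethoxy)-7-prenyl-2,3-dihydrobenzofuran-3-carboxylate
Product: 27 methyl 2-[2,4-bis(methoxymethoxy)-5-prenylphenyl]-6-(methoxymethoxy)-3-(phenylselanyl)-7-prenyl-2,3-dihydrobenzofuran-3-carboxylate (racemic; SePh cis to H-2 and trans to the C2 aryl), via lithium enolate 26 (not isolated)
Conditions: LiN(i-Pr)2 (1.2 equiv), THF, −78 °C; PhSeCl (1.3 equiv), −78 °C; aq. NH4Cl
Reagents that add atoms: benzeneselenenyl chloride, Cl[Se]c1ccccc1
Why: In this ester enolate selenenylation the base removes the C3 hydrogen (α to the ester and benzylic) and PhSeCl should add to the enolate face opposite the C2 aryl group, which sets the quaternary C3 centre with selenium cis to the C2 hydrogen as the later syn elimination needs, while ring opening of the enolate would be a retro-5-endo-trig process and should be slow at −78 °C.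

Step 15
Reactants: 27 methyl 2-[2,4-bis(methoxymethoxy)-5-prenylphenyl]-6-(methoxymethoxy)-3-(phenylselanyl)-7-prenyl-2,3-dihydrobenzofuran-3-carboxylate
Product: 29 methyl 2-[2,4-bis(methoxymethoxy)-5-prenylphenyl]-6-(methoxymethoxy)-7-prenylbenzofuran-3-carboxylate, via selenoxide 28 (not isolated)
Conditions: mCPBA (1.05 equiv), CH2Cl2, −78 °C; then i-Pr2NH (3 equiv), −78 °C → rt
Reagents that add atoms: none
Why: In this selenoxide syn elimination, oxidation at selenium with one equivalent of peracid at −78 °C outpaces alkene epoxidation, and on warming the selenoxide removes the only β-hydrogen (C2–H) through a five-membered cyclic transition state to give the aromatic benzofuran, erasing both stereocentres (the amine intercepts PhSeOH before it can add to the prenyl groups).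

Step 16
Reactants: 29 methyl 2-[2,4-bis(methoxymethoxy)-5-prenylphenyl]-6-(methoxymethoxy)-7-prenylbenzofuran-3-carboxylate
Product: 30 {2-[2,4-bis(methoxymethoxy)-5-prenylphenyl]-6-(methoxymethoxy)-7-prenylbenzofuran-3-yl}methanol
Conditions: i-Bu2AlH (2.5 equiv), CH2Cl2, −78 → 0 °C; aq. potassium sodium tartrate
Reagents that add atoms: none
Why: Hydride reduction of the ester with excess i-Bu2AlH should give the primary alcohol, since MOM acetals, prenyl groups and the benzofuran are inert to it at low temperature.

Step 17
Reactants: 30 {2-[2,4-bis(methoxymethoxy)-5-prenylphenyl]-6-(methoxymethoxy)-7-prenylbenzofuran-3-yl}methanol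
Product: 31 2-[2,4-bis(methoxymethoxy)-5-prenylphenyl]-6-(methoxymethoxy)-7-prenylbenzofuran-3-carbaldehyde
Conditions: MnO2 (activated, 15 equiv), CH2Cl2, rt
Reagents that add atoms: none
Why: MnO2 oxidises the benzofuran-3-ylmethanol as an activated benzylic-type alcohol and stops at the aldehyde.

Step 18
Reactants: 31 2-[2,4-bis(methoxymethoxy)-5-prenylphenyl]-6-(methoxymethoxy)-7-prenylbenzofuran-3-carbaldehyde
Product: 32 Eryvarin Q
Conditions: 3 M aq. HCl, MeOH–THF, 40 °C, stopped as soon as 31 is consumed
Reagents that add atoms: none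
Why: Acid-catalysed acetal exchange with methanol removes the three MOM groups as dimethoxymethane, the C3 formyl group by now deactivating the benzofuran, and dilute acid at mild temperature should spare the prenyl groups from cyclising onto the neighbouring phenols.

**Compound list**

1 | resorcinol | Oc1cccc(O)c1 | starting material
2 | 1,3-bis(methoxymethoxy)benzene | COCOc1cccc(OCOC)c1 | intermediate
3 | prenyl bromide (1-bromo-3-methylbut-2-ene) | CC(C)=CCBr | starting material
4 | [2,6-bis(methoxymethoxy)phenyl]lithium (not isolated) | [Li]c1c(OCOC)cccc1OCOC | intermediate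
5 | 1,3-bis(methoxymethoxy)-2-prenylbenzene | COCOc1cccc(OCOC)c1CC=C(C)C | intermediate
6 | dimethyl oxalate | COC(=O)C(=O)OC | starting material
7 | [2,4-bis(methoxymethoxy)-3-prenylphenyl]lithium (not isolated) | [Li]c1ccc(OCOC)c(CC=C(C)C)c1OCOC | intermediate
8 | methyl 2-[2,4-bis(methoxymethoxy)-3-prenylphenyl]-2-oxoacetate | COC(=O)C(=O)c1ccc(OCOC)c(CC=C(C)C)c1OCOC | intermediate
9 | methyl 2-[2-hydroxy-4-(methoxymethoxy)-3-prenylphenyl]-2-oxoacetate | COC(=O)C(=O)c1ccc(OCOC)c(CC=C(C)C)c1O | intermediate
10 | methyl 2-hydroxy-2-[2-hydroxy-4-(methoxymethoxy)-3-prenylphenyl]acetate (racemic) | COC(=O)C(O)c1ccc(OCOC)c(CC=C(C)C)c1O | intermediate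
11 | methyl 2-acetoxy-2-[2-acetoxy-4-(methoxymethoxy)-3-prenylphenyl]acetate (racemic) | COC(=O)C(OC(C)=O)c1ccc(OCOC)c(CC=C(C)C)c1OC(C)=O | intermediate
12 | methyl 2-acetoxy-2-[2-hydroxy-4-(methoxymethoxy)-3-prenylphenyl]acetate (racemic) | COC(=O)C(OC(C)=O)c1ccc(OCOC)c(CC=C(C)C)c1O | intermediate
13 | 4,6-dibromoresorcinol | Oc1cc(O)c(Br)cc1Br | starting material
14 | 1,5-dibromo-2,4-bis(methoxymethoxy)benzene | COCOc1cc(OCOC)c(Br)cc1Br | intermediate
15 | [5-bromo-2,4-bis(methoxymethoxy)phenyl]lithium (not isolated) | [Li]c1cc(Br)c(OCOC)cc1OCOC | intermediate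
16 | 1-bromo-2,4-bis(methoxymethoxy)-5-prenylbenzene | COCOc1cc(OCOC)c(CC=C(C)C)cc1Br | intermediate
17 | [2,4-bis(methoxymethoxy)-5-prenylphenyl]lithium (not isolated) | [Li]c1cc(CC=C(C)C)c(OCOC)cc1OCOC | intermediate
18 | 2,4-bis(methoxymethoxy)-5-prenylbenzaldehyde | COCOc1cc(OCOC)c(CC=C(C)C)cc1C=O | intermediate
19 | [2,4-bis(methoxymethoxy)-5-prenylphenyl]methanol | COCOc1cc(OCOC)c(CC=C(C)C)cc1CO | intermediate
20 | 1-(bromomethyl)-2,4-bis(methoxymethoxy)-5-prenylbenzene (not isolated) | COCOc1cc(OCOC)c(CC=C(C)C)cc1CBr | intermediate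
21 | [2,4-bis(methoxymethoxy)-5-prenylbenzyl]dimethylsulfonium bromide | C[S+](C)Cc1cc(CC=C(C)C)c(OCOC)cc1OCOC.[Br-] | intermediate
22 | dimethylsulfonium [2,4-bis(methoxymethoxy)-5-prenylphenyl]methylide (not isolated) | C[S+](C)[CH-]c1cc(CC=C(C)C)c(OCOC)cc1OCOC | intermediate
23 | methyl 2-[4-(methoxymethoxy)-6-oxo-5-prenylcyclohexa-2,4-dien-1-ylidene]acetate, the ortho-quinone methide (alkene geometry open, not isolated) | COC(=O)C=C1C=CC(OCOC)=C(CC=C(C)C)C1=O | intermediate
24 | betaine: 2-[2-(methoxycarbonyl)-1-(dimethylsulfonio)-1-aryl-ethyl-2-yl]phenoxide from C–C bond formation between 22 and 23 (diastereomer mixture, not isolated) | COC(=O)C(c1ccc(OCOC)c(CC=C(C)C)c1[O-])C(c1cc(CC=C(C)C)c(OCOC)cc1OCOC)[S+](C)C | intermediate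
25 | methyl trans-2-[2,4-bis(methoxymethoxy)-5-prenylphenyl]-6-(methoxymethoxy)-7-prenyl-2,3-dihydrobenzofuran-3-carboxylate (racemic, one enantiomer drawn) | COC(=O)[C@@H]1[C@@H](c2cc(CC=C(C)C)c(OCOC)cc2OCOC)Oc2c(CC=C(C)C)c(OCOC)ccc21 | intermediate
26 | lithium enolate of 25 at C3 (racemic, not isolated) | COC([O-])=C1[C@@H](c2cc(CC=C(C)C)c(OCOC)cc2OCOC)Oc2c(CC=C(C)C)c(OCOC)ccc21.[Li+] | intermediate
27 | methyl 2-[2,4-bis(methoxymethoxy)-5-prenylphenyl]-6-(methoxymethoxy)-3-(phenylselanyl)-7-prenyl-2,3-dihydrobenzofuran-3-carboxylate (racemic; SePh cis to H-2) | COC(=O)[C@@]1([Se]c2ccccc2)[C@@H](c2cc(CC=C(C)C)c(OCOC)cc2OCOC)Oc2c(CC=C(C)C)c(OCOC)ccc21 | intermediate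
28 | selenoxide of 27 (configuration at Se open, not isolated) | COC(=O)[C@@]1([Se](=O)c2ccccc2)[C@@H](c2cc(CC=C(C)C)c(OCOC)cc2OCOC)Oc2c(CC=C(C)C)c(OCOC)ccc21 | intermediate
29 | methyl 2-[2,4-bis(methoxymethoxy)-5-prenylphenyl]-6-(methoxymethoxy)-7-prenylbenzofuran-3-carboxylate | COC(=O)c1c(-c2cc(CC=C(C)C)c(OCOC)cc2OCOC)oc2c(CC=C(C)C)c(OCOC)ccc12 | intermediate
30 | {2-[2,4-bis(methoxymethoxy)-5-prenylphenyl]-6-(methoxymethoxy)-7-prenylbenzofuran-3-yl}methanol | OCc1c(-c2cc(CC=C(C)C)c(OCOC)cc2OCOC)oc2c(CC=C(C)C)c(OCOC)ccc12 | intermediate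
31 | 2-[2,4-bis(methoxymethoxy)-5-prenylphenyl]-6-(methoxymethoxy)-7-prenylbenzofuran-3-carbaldehyde | O=Cc1c(-c2cc(CC=C(C)C)c(OCOC)cc2OCOC)oc2c(CC=C(C)C)c(OCOC)ccc12 | intermediate
32 | Eryvarin Q, 2-(2,4-dihydroxy-5-prenylphenyl)-6-hydroxy-7-prenylbenzofuran-3-carbaldehyde | CC(C)=CCc1cc(-c2oc3c(CC=C(C)C)c(O)ccc3c2C=O)c(O)cc1O | target

**Step count**

Total: 18 steps. Longest linear sequence: 13 steps (steps 1–7, then 13–18); the ring B branch is 5 steps (8–12).

**Three steps most likely to fail**

Step 13. The ylide may be lost to Sommelet–Hauser rearrangement, the phenoxide may be O-benzylated by the sulfonium salt before acetate loss, or the quinone methide may dimerise before the ylide reaches it. The fallback sets out from 9 and 19 and comes back at 25, forming O1–C2 first and C2–C3 by carbenoid insertion. Mitsunobu etherification (PPh3, DIAD, THF, 0 °C → rt) of phenol 9 with alcohol 19 would give methyl 2-[2-{[2,4-bis(methoxymethoxy)-5-prenylbenzyl]oxy}-4-(methoxymethoxy)-3-prenylphenyl]-2-oxoacetate F1. Condensation with TsNHNH2 (MeOH, 50 °C) would give its tosylhydrazone F2, and Bamford–Stevens elimination (DBU, CH2Cl2, rt) the methyl aryldiazoacetate F3. Rh2(OAc)4 (1 mol %, CH2Cl2, rt) should then effect intramolecular carbenoid insertion into the benzylic ether C–H bond, closing the dihydrofuran ring to 25. Either relative configuration at C2/C3 serves, because step 14 planarises C3.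

Step 14. The C3 enolate may open the ring by β-elimination of the aryloxide, or selenium may be delivered syn to the aryl group, which leaves no hydrogen for syn elimination. The fallback sets out from 25 and comes back at 29 without an enolate: DDQ (1.5 equiv, 1,4-dioxane, 80 °C) removes hydride from C2 (benzylic and α to oxygen) and a proton from C3, the known dehydrogenation of 2-aryl-2,3-dihydrobenzofuran-3-carboxylates. The phenols stay MOM-capped, which blocks DDQ-induced chromene formation at the prenyl groups. This fallback makes no new compound (F0).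

Step 4. Both MOM groups may be cleaved, or the freed phenol may add to the neighbouring prenyl double bond under Lewis acid. The fallback sets out from 8 and comes back at 9. Both MOM groups are removed (1 M HCl, MeOH, rt) to give methyl 2-(2,4-dihydroxy-3-prenylphenyl)-2-oxoacetate F4. Re-protection with MOMCl (1.1 equiv), K2CO3, acetone, 0 °C → rt should then alkylate only the 4-OH, because the 2-OH is tied up in a hydrogen bond to the ketone.

**Further compounds**

F1 | step 13 | methyl 2-[2-{[2,4-bis(methoxymethoxy)-5-prenylbenzyl]oxy}-4-(methoxymethoxy)-3-prenylphenyl]-2-oxoacetate | COC(=O)C(=O)c1ccc(OCOC)c(CC=C(C)C)c1OCc1cc(CC=C(C)C)c(OCOC)cc1OCOC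
F2 | step 13 | tosylhydrazone of F1 (C=N geometry open) | COC(=O)C(=NNS(=O)(=O)c1ccc(C)cc1)c1ccc(OCOC)c(CC=C(C)C)c1OCc1cc(CC=C(C)C)c(OCOC)cc1OCOC
F3 | step 13 | methyl 2-diazo-2-[2-{[2,4-bis(methoxymethoxy)-5-prenylbenzyl]oxy}-4-(methoxymethoxy)-3-prenylphenyl]acetate | COC(=O)C(=[N+]=[N-])c1ccc(OCOC)c(CC=C(C)C)c1OCc1cc(CC=C(C)C)c(OCOC)cc1OCOC
F0 | step 14 | none | none
F4 | step 4 | methyl 2-(2,4-dihydroxy-3-prenylphenyl)-2-oxoacetate | COC(=O)C(=O)c1ccc(O)c(CC=C(C)C)c1O
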